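The numbers in the tables stem from a simulated flask from invented constants, and the scatter is random.

The easy step is the ceiling. The green run reaches 100.0% of the electrophile charged, so each electrophile can give one target, and I take the partners to go one to one, so that where nucleophile is the limiting reagent the target, as a fraction of the electrophile charged, stops at the charge ratio s, nucleophile over electrophile: 0.440 for teal, 0.300 for south-west.

| setting | teal | green | west | south-west | north-west | north | south |
|---|---|---|---|---|---|---|---|
| electrophile | 0.050 M | 0.050 M | 0.050 M | 0.050 M | 0.050 M | 0.050 M | 0.050 M |
| nucleophile | 0.022 M | 0.22 M | 0.100 M | 0.0150 M | 0.150 M | 0.0500 M | 0.0800 M |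
| free base | 0.15 M | 0.15 M | 0.150 M | 0.150 M | 0.150 M | 0.150 M | 0.150 M |
| remark | run made earlier | run made earlier |  |  |  |  |  |
| time |  |  | 5.0 min | 5.0 min | 5.0 min | 5.0 min | 5.0 min |

| teal: time / min | teal: target / % | green: time / min | green: target / % |
|---|---|---|---|
| 0.250 | 7.6 | 0.417 | 64.3 |
| 0.833 | 16.3 | 0.667 | 79.6 |
| 1.33 | 19.8 | 1.00 | 88.8 |
| 2.00 | 25.7 | 1.33 | 94.7 |
| 3.00 | 31.4 | 2.00 | 97.8 |
| 4.00 | 34.6 | 3.00 | 100.0 |
| 5.00 | 37.7 | 5.00 | 99.8 |

(standard deviation of a reading: 0.5 percentage points)

- the analysis behind the earlier runs scatters by 0.5 percentage points, standard deviation
- a reading or a percentage of target counts all its forms, free or not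

1. the flasks put in order of amount of target, in percent of the electrophile charged, best first, at 5.0 min (west / south-west / north-west / north / south)
2. the amount of target, in percent of the electrophile charged of the flask you put first, at 5.0 min
3. the amount of target, in percent of the electrophile charged of the flask you put last, at 5.0 min

I follow one nucleophile molecule: at each moment it is either taken or waits, and its chance of being taken goes with the electrophile still left. Both partners lose the same amount, so electrophile left minus s times nucleophile left holds at the gap, the excess of electrophile as a fraction of its charge. I read teal at 5.00 min: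

electrophile left = 62.3%, nucleophile left = 0.143, gap = 0.560

clock = ln(electrophile left / nucleophile left) / gap = 2.63

The clock is the rate constant times the electrophile charge times the time, a count of the chances a nucleophile molecule has had of meeting electrophile. South-west shares teal's electrophile charge, free base charge and time, so I carry the clock over unchanged, with south-west's gap:

nucleophile left = gap / (exp(gap × clock) − s) = 0.700 / (exp(1.84) − 0.300) = 0.117

target = s × (1 − nucleophile left) = 26.5%

In my reckoning south-west's nucleophile is taken more surely than teal's, 0.117 left against 0.143, because its excess of electrophile is wider, yet I put south-west lower than teal's reading of 37.7% because its ceiling stands lower. The same rule with north-west's ratio gives 99.7%, and I rank the flasks by nucleophile charge.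

The forecast, holding that “excess nucleophile does no harm”, says north-west > west > south > north > south-west, with 99.6% first and 26.4% last, against my 99.7% and 26.5%.

    free base ⇌ dormant form (K = 0.130, k = 0.00580 s⁻¹)
    electrophile + nucleophile → acid set free + target (k = 0.230 L mol⁻¹ s⁻¹)
    nucleophile + acid set free ⇌ protonated nucleophile, settled at all times (K = 340 L mol⁻¹)
    acid set free + free base ⇌ salt of the base (K = 1000 L mol⁻¹, k = 0.600 L mol⁻¹ s⁻¹)
    crystals ⇌ target, rate k5*(cs5 - [target]) while solid is left; crystals form when [target] > cs5 (solubility = 10.0 mM, k = 0.0570 s⁻¹)

The flasks come out north-west > west > south > north > south-west, with 99.5% first and 27.0% last, so south-west stands 3 percentage points under its ceiling. At 5.00 min, of south-west's nucleophile charge, 8.97% is free and 0.934% protonated, against the 11.7% reckoned left. Scaled down to 2.0 min, the clock of 2.63 becomes 1.05, which puts south-west at 18.2% of target at that time, and south-west read then holds 18.7%.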